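Praesorether G is a symmetric, achiral pentaaryl: two outer benzoate rings A, two aryloxy-resorcinol rings B and a central resorcinol ring C. In ring C the methyl carbon C6 is flanked by the bridge-bearing C1 and C5, C2 and C4 carry OH and C3 is CH; this is a heptane-3,5-dione (C1–C5) whose outer α-carbons are clasped by one acetyl carbon (C6). Everything rests on that [5+1] disconnection: a symmetric 1,7-bis(ring B)heptane-3,5-dione is C-acetylated at one outer α-carbon and closes by aldol aromatisation through the other, forming C1–C6, C5–C6 and ring C with both arms already in place. Rings A are attached last by double SNAr.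

Key step: step 8

Remark on the chemistry: the target has no stereocentre and is achiral (its SMILES carries no stereodescriptor), so there is no enantiomer to select and no step sets configuration.

Conventions: the ring C numbers of the overview are also used for the corresponding chain carbons of 13 and 15. ArB = 3-(benzyloxy)-2,6-bis(methoxymethoxy)-4-methylphenyl. Aryllithiums and covalent intermediates of one-pot sequences are numbered; enolates and tetrahedral adducts are treated as forms of the numbered compounds.

Step 1
Reactants: 1 2,4-dihydroxy-6-methylbenzaldehyde (orcinaldehyde)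
Product: 2 2,4-bis(methoxymethoxy)-6-methylbenzaldehyde
Conditions: MOMCl (3 equiv), iPr2NEt, CH2Cl2, 0 to 40 °C
Reagents that add atoms: chloromethyl methyl ether, COCCl
Why: Williamson-type O-alkylation of both phenols by the reactive α-chloro ether under amine base; excess reagent and warming should also cap the hydrogen-bonded 2-OH.

Step 2
Reactants: 2 2,4-bis(methoxymethoxy)-6-methylbenzaldehyde
Product: 4 2,4-bis(methoxymethoxy)-6-methylphenol, via aryl formate 3 (not isolated)
Conditions: mCPBA, CH2Cl2, 0 °C to rt; aq. Na2SO3/NaHCO3 wash; then K2CO3 (cat.), MeOH, rt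
Reagents that add atoms: 3-chloroperoxybenzoic acid, OOC(=O)c1cccc(Cl)c1
Why: Dakin-type Baeyer–Villiger oxidation, in which the electron-rich aryl group migrates to give the formate, followed by carbonate-catalysed methanolysis that leaves the MOM acetals untouched.

Step 3
Reactants: 4 2,4-bis(methoxymethoxy)-6-methylphenol
Product: 5 2-(benzyloxy)-1,5-bis(methoxymethoxy)-3-methylbenzene
Conditions: BnBr, K2CO3, DMF, rt
Reagents that add atoms: benzyl bromide, BrCc1ccccc1
Why: Williamson ether synthesis; the benzyl group marks the one oxygen that must later be freed alone for diaryl ether formation.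

Step 4
Reactants: 5 2-(benzyloxy)-1,5-bis(methoxymethoxy)-3-methylbenzene
Product: 7 3-(benzyloxy)-2,6-bis(methoxymethoxy)-4-methylbenzaldehyde, via aryllithium 6 (not isolated)
Conditions: n-BuLi, THF, −78 to −20 °C; DMF, −78 °C to rt; H2O
Reagents that add atoms: N,N-dimethylformamide, CN(C)C=O
Why: Directed ortho-metalation at the C–H flanked by the two chelating MOM ethers (by far the most acidic ring position, reached at low temperature before the benzyl ether can be deprotonated), then Bouveault formylation of the aryllithium.

Step 5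
Reactants: 7 3-(benzyloxy)-2,6-bis(methoxymethoxy)-4-methylbenzaldehyde
Product: 8 [3-(benzyloxy)-2,6-bis(methoxymethoxy)-4-methylphenyl]methanol
Conditions: NaBH4, MeOH/THF, 0 °C
Reagents that add atoms: none
Why: Borohydride reduction of the aryl aldehyde, to which acetals and the benzyl ether are inert.

Step 6
Reactants: 8 [3-(benzyloxy)-2,6-bis(methoxymethoxy)-4-methylphenyl]methanol
Product: 10 3-(benzyloxy)-2,6-bis(methoxymethoxy)-4-methylbenzyl chloride, via benzylic mesylate 9 (not isolated)
Conditions: MsCl, Et3N, CH2Cl2, 0 °C to rt; used crude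
Reagents that add atoms: methanesulfonyl chloride, CS(=O)(=O)Cl
Why: O-Sulfonylation followed by in situ substitution by the chloride released from MsCl, which is fast for a 2,6-dialkoxybenzylic mesylate and stays base-buffered so the MOM groups see no HX; the chloride is chosen because it should tolerate work-up better than the bromide.

Step 7
Reactants: 10 3-(benzyloxy)-2,6-bis(methoxymethoxy)-4-methylbenzyl chloride (2 equiv); 11 acetylacetone
Product: 13 1,7-bis[3-(benzyloxy)-2,6-bis(methoxymethoxy)-4-methylphenyl]heptane-3,5-dione, via monoalkylated diketone 12 (not isolated)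
Conditions: 11, LDA (2.1 equiv), THF, 0 °C; 10 (1 equiv), −78 to 0 °C; LDA (1.1 equiv), 0 °C; 10 (1 equiv), −78 °C to rt; H2O
Reagents that add atoms: none
Why: γ-Alkylation of the β-diketone 1,3-dianion at its terminal carbon, repeated after re-deprotonation, which should occur at the remaining methyl group and not at the already substituted methylene, so that both benzyl groups end up at the chain termini.

Step 8
Reactants: 13 1,7-bis[3-(benzyloxy)-2,6-bis(methoxymethoxy)-4-methylphenyl]heptane-3,5-dione; 14 methyl acetate
Product: 16 4,6-bis{[3-(benzyloxy)-2,6-bis(methoxymethoxy)-4-methylphenyl]methyl}-5-methylbenzene-1,3-diol, via triketone 15 (not isolated)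
Conditions: LDA (3.2 equiv), THF, −78 to 0 °C; MeOAc (2 equiv), −78 to 0 °C; AcOH; crude 15: DBU, PhMe, 50 °C
Reagents that add atoms: none
Why: LDA removes the C3 proton and one outer α-proton (C1) of 13, and the outer carbanion of this dianion adds to methyl acetate and expels methoxide (Claisen acylation, bond C1–C6), the third equivalent of amide holding the more acidic triketone 15 as its polyanion so that it does not quench unreacted dianion. After protonation, DBU ionises the unsubstituted C2–C3–C4 diketone unit of 15, the other outer methylene C5 adds through its enolate to the acetyl carbonyl C6 (bond C5–C6), and E1cB loss of water followed by enolisation of both ring carbonyls should give the resorcinol irreversibly. The closest known reaction types are the terminal acylation of β-diketone dianions by esters and the base-induced cyclisation of heptane-2,4,6-triones to orcinol-type resorcinols. Ring C closes in a 6-(enolendo)-exo-trig aldol, the enolate C4=C5 bond lying inside the new ring and the attacked C6=O outside it, and no stereocentre survives (C1 of 15 becomes aromatic). The selectivity needed is attack of C5 on the acetyl carbonyl and not attack of the acetyl methyl on the C4 carbonyl: the C2–C3–C4 diketone, unsubstituted at C3, is the more acidic one and sits as a delocalised enolate whose carbonyl carbons are poor electrophiles, whereas the acetyl group next to the alkylated, little-enolised C1 remains a true ketone, and closure of a chain methylene onto a methyl ketone is also the usual course when 2,5- and 2,6-alkanediones cyclise to 2-alkyl-3-methylcycloalkenones.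

Step 9
Reactants: 16 4,6-bis{[3-(benzyloxy)-2,6-bis(methoxymethoxy)-4-methylphenyl]methyl}-5-methylbenzene-1,3-diol
Product: 17 1,5-bis(methoxymethoxy)-3-methyl-2,4-bis{[3-(benzyloxy)-2,6-bis(methoxymethoxy)-4-methylphenyl]methyl}benzene
Conditions: MOMCl, iPr2NEt, CH2Cl2, 0 °C to rt
Reagents that add atoms: chloromethyl methyl ether, COCCl
Why: Williamson-type O-alkylation of the two ring C phenols, masking them so that only the ring B oxygens freed in the next step can act as SNAr nucleophiles.

Step 10
Reactants: 17 1,5-bis(methoxymethoxy)-3-methyl-2,4-bis{[3-(benzyloxy)-2,6-bis(methoxymethoxy)-4-methylphenyl]methyl}benzene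
Product: 18 3,3'-{[4,6-bis(methoxymethoxy)-2-methyl-1,3-phenylene]bis(methylene)}bis[2,4-bis(methoxymethoxy)-6-methylphenol]
Conditions: H2 (1 atm), Pd/C, EtOAc/MeOH, rt; handled under Ar
Reagents that add atoms: none
Why: Heterogeneous hydrogenolysis of the two benzyl aryl ethers; MOM acetals and the diarylmethane C–C bonds should not be cleaved under neutral conditions.

Step 11
Reactants: 19 3-fluoro-5-methylphenol
Product: 20 4-bromo-3-fluoro-5-methylphenol
Conditions: NBS, MeCN, −20 to 0 °C
Reagents that add atoms: N-bromosuccinimide, BrN1C(=O)CCC1=O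
Why: Electrophilic aromatic bromination directed para to the hydroxyl group, the normal outcome for 3,5-disubstituted phenols with NBS in acetonitrile.

Step 12
Reactants: 20 4-bromo-3-fluoro-5-methylphenol
Product: 21 2-bromo-1-fluoro-5-(methoxymethoxy)-3-methylbenzene
Conditions: MOMCl, iPr2NEt, CH2Cl2, 0 °C to rt
Reagents that add atoms: chloromethyl methyl ether, COCCl
Why: Williamson-type MOM protection; the acetal then cooperates with fluorine in the metalation and keeps this phenol from deactivating the later SNAr.

Step 13
Reactants: 21 2-bromo-1-fluoro-5-(methoxymethoxy)-3-methylbenzene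
Product: 23 3-bromo-2-fluoro-6-(methoxymethoxy)-4-methylbenzaldehyde, via aryllithium 22 (not isolated)
Conditions: LDA, THF, −78 °C; DMF, −78 °C to rt; H2O
Reagents that add atoms: N,N-dimethylformamide, CN(C)C=O
Why: Directed ortho-lithiation by the amide base at the C–H flanked by F and OMOM (no Br/Li exchange with LDA, no LiF loss at −78 °C), then Bouveault formylation.

Step 14
Reactants: 23 3-bromo-2-fluoro-6-(methoxymethoxy)-4-methylbenzaldehyde
Product: 24 methyl 2-fluoro-3-formyl-4-(methoxymethoxy)-6-methylbenzoate
Conditions: Pd(OAc)2 (cat.), Xantphos, CO (1 atm), MeOH (5 equiv), iPr2NEt, PhMe, 80 °C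
Reagents that add atoms: carbon monoxide, [C-]#[O+]; methanol, CO
Why: Palladium-catalysed alkoxycarbonylation (oxidative addition into C–Br, CO insertion, methanolysis of the acyl–palladium); a wide-bite-angle ligand should handle the di-ortho-substituted bromide, and a hindered amine with little methanol in toluene should keep the activated C–F bond from methanolysis.

Step 15
Reactants: 18 3,3'-{[4,6-bis(methoxymethoxy)-2-methyl-1,3-phenylene]bis(methylene)}bis[2,4-bis(methoxymethoxy)-6-methylphenol]; 24 methyl 2-fluoro-3-formyl-4-(methoxymethoxy)-6-methylbenzoate (2.4 equiv)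
Product: 25 octakis(methoxymethyl) ether of praesorether G (all eight phenolic OH groups of rings A, B and C as MOM ethers)
Conditions: Cs2CO3, DMSO, 70 °C, Ar
Reagents that add atoms: none
Why: Twofold addition–elimination SNAr, in which each caesium phenoxide attacks the fluorine-bearing carbon whose Meisenheimer intermediate is stabilised by the ortho formyl and ortho ester groups; every other phenol is capped.

Step 16
Reactants: 25 octakis(methoxymethyl) ether of praesorether G
Product: 26 praesorether G
Conditions: HCl (1.25 M in MeOH), THF, rt to 40 °C; H2O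
Reagents that add atoms: none
Why: Acid-catalysed acetal cleavage of all eight MOM ethers; methanol should trap the methoxymethyl cations as dimethoxymethane before they alkylate the electron-rich rings, methanolysis of the methyl esters is degenerate, and any dimethyl acetal at the aldehydes reverts on aqueous work-up.

Compound list
1 | 2,4-dihydroxy-6-methylbenzaldehyde (orcinaldehyde) | Cc1cc(O)cc(O)c1C=O | starting material
2 | 2,4-bis(methoxymethoxy)-6-methylbenzaldehyde | Cc1cc(OCOC)cc(OCOC)c1C=O | intermediate
3 | 2,4-bis(methoxymethoxy)-6-methylphenyl formate (in situ) | Cc1cc(OCOC)cc(OCOC)c1OC=O | intermediate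
4 | 2,4-bis(methoxymethoxy)-6-methylphenol | Cc1cc(OCOC)cc(OCOC)c1O | intermediate
5 | 2-(benzyloxy)-1,5-bis(methoxymethoxy)-3-methylbenzene | Cc1cc(OCOC)cc(OCOC)c1OCc1ccccc1 | intermediate
6 | [3-(benzyloxy)-2,6-bis(methoxymethoxy)-4-methylphenyl]lithium (in situ) | Cc1cc(OCOC)c([Li])c(OCOC)c1OCc1ccccc1 | intermediate
7 | 3-(benzyloxy)-2,6-bis(methoxymethoxy)-4-methylbenzaldehyde | Cc1cc(OCOC)c(C=O)c(OCOC)c1OCc1ccccc1 | intermediate
8 | [3-(benzyloxy)-2,6-bis(methoxymethoxy)-4-methylphenyl]methanol | Cc1cc(OCOC)c(CO)c(OCOC)c1OCc1ccccc1 | intermediate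
9 | 3-(benzyloxy)-2,6-bis(methoxymethoxy)-4-methylbenzyl methanesulfonate (in situ) | Cc1cc(OCOC)c(COS(C)(=O)=O)c(OCOC)c1OCc1ccccc1 | intermediate
10 | 3-(benzyloxy)-2,6-bis(methoxymethoxy)-4-methylbenzyl chloride | Cc1cc(OCOC)c(CCl)c(OCOC)c1OCc1ccccc1 | intermediate
11 | acetylacetone (pentane-2,4-dione) | CC(=O)CC(C)=O | starting material
12 | 6-[3-(benzyloxy)-2,6-bis(methoxymethoxy)-4-methylphenyl]hexane-2,4-dione (in situ) | CC(=O)CC(=O)CCc1c(OCOC)cc(C)c(OCc2ccccc2)c1OCOC | intermediate
13 | 1,7-bis[3-(benzyloxy)-2,6-bis(methoxymethoxy)-4-methylphenyl]heptane-3,5-dione | O=C(CCc1c(OCOC)cc(C)c(OCc2ccccc2)c1OCOC)CC(=O)CCc1c(OCOC)cc(C)c(OCc2ccccc2)c1OCOC | intermediate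
14 | methyl acetate | CC(=O)OC | starting material
15 | 8-ArB-3-(ArB-methyl)octane-2,4,6-trione, ArB as defined above (in situ; racemic, enolisable C3) | CC(=O)C(Cc1c(OCOC)cc(C)c(OCc2ccccc2)c1OCOC)C(=O)CC(=O)CCc1c(OCOC)cc(C)c(OCc2ccccc2)c1OCOC | intermediate
16 | 4,6-bis{[3-(benzyloxy)-2,6-bis(methoxymethoxy)-4-methylphenyl]methyl}-5-methylbenzene-1,3-diol | Cc1c(Cc2c(OCOC)cc(C)c(OCc3ccccc3)c2OCOC)c(O)cc(O)c1Cc1c(OCOC)cc(C)c(OCc2ccccc2)c1OCOC | intermediate
17 | 1,5-bis(methoxymethoxy)-3-methyl-2,4-bis{[3-(benzyloxy)-2,6-bis(methoxymethoxy)-4-methylphenyl]methyl}benzene | Cc1c(Cc2c(OCOC)cc(C)c(OCc3ccccc3)c2OCOC)c(OCOC)cc(OCOC)c1Cc1c(OCOC)cc(C)c(OCc2ccccc2)c1OCOC | intermediate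
18 | 3,3'-{[4,6-bis(methoxymethoxy)-2-methyl-1,3-phenylene]bis(methylene)}bis[2,4-bis(methoxymethoxy)-6-methylphenol] | Cc1c(Cc2c(OCOC)cc(C)c(O)c2OCOC)c(OCOC)cc(OCOC)c1Cc1c(OCOC)cc(C)c(O)c1OCOC | intermediate
19 | 3-fluoro-5-methylphenol | Cc1cc(O)cc(F)c1 | starting material
20 | 4-bromo-3-fluoro-5-methylphenol | Cc1cc(O)cc(F)c1Br | intermediate
21 | 2-bromo-1-fluoro-5-(methoxymethoxy)-3-methylbenzene | Cc1cc(OCOC)cc(F)c1Br | intermediate
22 | [3-bromo-2-fluoro-6-(methoxymethoxy)-4-methylphenyl]lithium (in situ) | Cc1cc(OCOC)c([Li])c(F)c1Br | intermediate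
23 | 3-bromo-2-fluoro-6-(methoxymethoxy)-4-methylbenzaldehyde | Cc1cc(OCOC)c(C=O)c(F)c1Br | intermediate
24 | methyl 2-fluoro-3-formyl-4-(methoxymethoxy)-6-methylbenzoate | COC(=O)c1c(C)cc(OCOC)c(C=O)c1F | intermediate
25 | octakis(methoxymethyl) ether of praesorether G | COC(=O)c1c(C)cc(OCOC)c(C=O)c1Oc1c(C)cc(OCOC)c(Cc2c(OCOC)cc(OCOC)c(Cc3c(OCOC)cc(C)c(Oc4c(C=O)c(OCOC)cc(C)c4C(=O)OC)c3OCOC)c2C)c1OCOC | intermediate
26 | praesorether G | COC(=O)c1c(C)cc(O)c(C=O)c1Oc1c(C)cc(O)c(Cc2c(O)cc(O)c(Cc3c(O)cc(C)c(Oc4c(C=O)c(O)cc(C)c4C(=O)OC)c3O)c2C)c1O | target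

Total step count: 16 steps. Longest linear sequence: 12 steps (steps 1–10, 15 and 16, from orcinaldehyde).

Steps most likely to fail

Step 8. The dianion of 13 may act only as a base toward methyl acetate or toward the first-formed triketone and be re-protonated. The triketone may also close through its acetyl methyl onto the C4 carbonyl, or lose the acetyl group again by retro-Claisen cleavage. The fallback takes ring C from a commercial arene and makes the two bridges by cross-coupling. Orcinol (5-methylresorcinol, Cc1cc(O)cc(O)c1) is protected with MOMCl/iPr2NEt to give 1,3-bis(methoxymethoxy)-5-methylbenzene F1. NBS (2 equiv, MeCN) should brominate F1 at the two positions next to the methyl group, each para to one acetal oxygen, to give 2,4-dibromo-1,5-bis(methoxymethoxy)-3-methylbenzene F2. Chloride 10 is converted with zinc dust and LiCl in THF into [3-(benzyloxy)-2,6-bis(methoxymethoxy)-4-methylbenzyl]zinc chloride F3. A double Negishi coupling of F3 with F2 (Pd(OAc)2/SPhos, THF, 50 °C) should then give 17. The fallback sets out from 10 and rejoins the route at 17.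

Step 15. The doubly ortho-substituted phenoxides may not reach a carbon flanked by formyl and ester groups. On prolonged heating they could attack the methyl ester instead (demethylation or acyl transfer), or only one of the two ethers may form. The fallback makes the ethers before the esters. Bis-phenol 18 is condensed with bromoaldehyde 23 (K2CO3, DMAc, 110 °C), an ordinary SNAr of a 2-fluorobenzaldehyde in which the reacting carbon is flanked by formyl and a bromine atom. This should give the bis(6-bromo-2-formyl-3-(methoxymethoxy)-5-methylphenyl) ether of 18 F4. Double palladium-catalysed methoxycarbonylation of F4 under the conditions of step 14 then installs both esters. The fallback sets out from 18 and 23 and returns at 25.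

Step 14. Oxidative addition into the di-ortho-substituted C–Br bond may be slow, so that methanolysis of the C–F bond (more activated once the ester is in place) or hydrodebromination competes. The fallback carboxylates by halogen–metal exchange with the aldehyde masked. Aldehyde 23 is converted with HC(OMe)3 and catalytic PPTS in MeOH at rt, which should spare the aryl MOM ether, into 2-bromo-4-(dimethoxymethyl)-3-fluoro-5-(methoxymethoxy)-1-methylbenzene F5. Br/Li exchange (n-BuLi, THF, −78 °C) and trapping with methyl chloroformate give methyl 3-(dimethoxymethyl)-2-fluoro-4-(methoxymethoxy)-6-methylbenzoate F6. Brief treatment with PPTS in wet acetone releases the aldehyde. The fallback sets out from 23 and returns at 24.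

Further compounds
F1 | step 8 | 1,3-bis(methoxymethoxy)-5-methylbenzene | Cc1cc(OCOC)cc(OCOC)c1
F2 | step 8 | 2,4-dibromo-1,5-bis(methoxymethoxy)-3-methylbenzene | Cc1c(Br)c(OCOC)cc(OCOC)c1Br
F3 | step 8 | [3-(benzyloxy)-2,6-bis(methoxymethoxy)-4-methylbenzyl]zinc chloride | Cl[Zn]Cc1c(OCOC)cc(C)c(OCc2ccccc2)c1OCOC
F4 | step 15 | bis(6-bromo-2-formyl-3-(methoxymethoxy)-5-methylphenyl) ether of 18 | Brc1c(C)cc(OCOC)c(C=O)c1Oc1c(C)cc(OCOC)c(Cc2c(OCOC)cc(OCOC)c(Cc3c(OCOC)cc(C)c(Oc4c(C=O)c(OCOC)cc(C)c4Br)c3OCOC)c2C)c1OCOC
F5 | step 14 | 2-bromo-4-(dimethoxymethyl)-3-fluoro-5-(methoxymethoxy)-1-methylbenzene | COC(OC)c1c(OCOC)cc(C)c(Br)c1F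
F6 | step 14 | methyl 3-(dimethoxymethyl)-2-fluoro-4-(methoxymethoxy)-6-methylbenzoate | COC(=O)c1c(C)cc(OCOC)c(C(OC)OC)c1F
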